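**Strategy.** The cyclohexane is opened at the bond between its ring CH2 and the ring CH that carries the 1,1-disubstituted olefin. Because the Cl–C–C(CH3)–OH chlorohydrin is a masked ring olefin, both atoms of this bond are allylic, so the six-membered ring is a limonene-type 1,5-diene. One Lewis-acid step closes it: a linalyl-type vinyl oxirane ionises to a cisoid allyl cation that is captured by a silicon-tethered allylsilane. This forms the ring, sets the methine stereocentre cis to the neighbouring oxygen, creates the C=C(CH3) and C=CH2 olefins and frees the allylic hydroxyl. The precursor is a 1,2-oxasiline (cyclic allylsiloxane) carrying the vinyl oxirane, assembled from an epoxy alcohol and an allylsilane angelate by silylation and metathesis.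

Key step: step 10

Remark: (E)-3-methylpent-2-en-4-yn-1-ol, methyl (S)-glycidate, (chloromethyl)dimethylsilane, the two Grignard reagents, angelic acid and angelic anhydride are taken as commercial; only substrates, intermediates and products are numbered, and where CIP priorities change along the route the SMILES are authoritative.

**Step 1**
Reactants: 1 (E)-3-methylpent-2-en-4-yn-1-ol
Product: 2 (E)-3-methylpent-2-en-4-ynal
Conditions: activated MnO2 (10 equiv), CH2Cl2, rt
Reagents that add atoms: none
Why: Allylic alcohol oxidation with MnO2 is selective for the allylic hydroxyl and should leave the alkyne and the olefin geometry untouched.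

**Step 2**
Reactants: 2 (E)-3-methylpent-2-en-4-ynal
Product: 3 rac-(E)-5-methylhepta-1,4-dien-6-yn-3-ol
Conditions: CH2=CHMgBr (1.2 equiv), THF, −78 °C; aq. NH4Cl
Reagents that add atoms: vinylmagnesium bromide, C=C[Mg]Br
Why: Grignard 1,2-addition to the enal at low temperature should outrun deprotonation of the terminal alkyne and give the racemic bis-allylic alcohol.

**Step 3**
Reactants: 3 rac-(E)-5-methylhepta-1,4-dien-6-yn-3-ol
Product: 4 (S)-1-[(2S,3S)-3-ethynyl-3-methyloxiran-2-yl]prop-2-en-1-ol
Conditions: Ti(OiPr)4 (0.15 equiv), L-(+)-DIPT (0.2 equiv), t-BuOOH (0.5 equiv), 4 Å MS, CH2Cl2, −20 °C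
Reagents that add atoms: tert-butyl hydroperoxide, CC(C)(C)OO
Why: Sharpless asymmetric epoxidation run as a kinetic resolution: with L-(+)-DIPT only the (S)-alcohol should be epoxidised quickly, at its trisubstituted olefin and on the face set by the tartrate, which fixes the carbinol and both oxirane carbons (erythro), while the (R)-alcohol and the monosubstituted vinyl group react far more slowly and the unreacted alcohol is separated.

**Step 4**
Reactants: 4 (S)-1-[(2S,3S)-3-ethynyl-3-methyloxiran-2-yl]prop-2-en-1-ol
Product: 5 (S)-1-[(2S,3S)-3-ethenyl-3-methyloxiran-2-yl]prop-2-en-1-ol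
Conditions: H2 (1 atm), Pd/CaCO3–Pb(OAc)2 (Lindlar catalyst), quinoline, EtOAc, rt
Reagents that add atoms: none
Why: Lindlar semi-hydrogenation should reduce only the terminal alkyne to the vinyl group and touch no stereocentre.

**Step 5**
Reactants: 6 methyl (S)-oxirane-2-carboxylate (methyl (S)-glycidate)
Product: 7 methyl (S)-2-hydroxy-5-methylhex-4-enoate
Conditions: Me2C=CHMgBr (1.3 equiv), CuI (10 mol%), THF, −40 °C; aq. NH4Cl
Reagents that add atoms: 2-methylprop-1-enylmagnesium bromide, CC(C)=C[Mg]Br
Why: Copper-catalysed Grignard opening of the glycidic ester (SN2 at the unsubstituted oxirane carbon) leaves the glycidate stereocentre untouched, and this centre becomes the (S)-carbinol of the side chain.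

**Step 6**
Reactants: 7 methyl (S)-2-hydroxy-5-methylhex-4-enoate
Product: 9 (S)-2-[(dimethylsilyl)methyl]-6-methylhepta-1,5-dien-3-ol, via bis(silylmethyl)carbinol 8 (not isolated)
Conditions: HMe2SiCH2MgCl (5 equiv; from ClCH2SiMe2H and Mg, THF), CeCl3 (5 equiv), THF, −78 °C → rt; aq. NH4Cl; then SiO2, CH2Cl2, rt
Reagents that add atoms: (dimethylsilyl)methylmagnesium chloride, C[SiH](C)C[Mg]Cl
Why: Double addition of the silylmethyl organocerium reagent to the ester followed by acid-promoted Peterson olefination of the tertiary β-hydroxysilane should give the 2-substituted allylsilane; the free hydroxyl is carried as its alkoxide by excess reagent and the stereocentre is not involved.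

**Step 7**
Reactants: 9 (S)-2-[(dimethylsilyl)methyl]-6-methylhepta-1,5-dien-3-ol
Product: 10 (S)-2-[(dimethylsilyl)methyl]-6-methylhepta-1,5-dien-3-yl (Z)-2-methylbut-2-enoate
Conditions: angelic acid, 2,4,6-trichlorobenzoyl chloride, Et3N, toluene, rt; then 9, 80 °C
Reagents that add atoms: angelic acid, C/C=C(/C)C(=O)O
Why: Yamaguchi-type esterification through the mixed anhydride without DMAP should acylate the secondary allylic alcohol without Z-to-E isomerisation of the angelate, and the Si–H bond is inert to these conditions.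

**Step 8**
Reactants: 5 (S)-1-[(2S,3S)-3-ethenyl-3-methyloxiran-2-yl]prop-2-en-1-ol, 10 (S)-2-[(dimethylsilyl)methyl]-6-methylhepta-1,5-dien-3-yl (Z)-2-methylbut-2-enoate
Product: 11 (S)-2-{[dimethyl({(S)-1-[(2S,3S)-3-ethenyl-3-methyloxiran-2-yl]prop-2-en-1-yl}oxy)silyl]methyl}-6-methylhepta-1,5-dien-3-yl (Z)-2-methylbut-2-enoate
Conditions: Rh2(O2CC3F7)4 (1 mol%), CH2Cl2, 0 °C → rt
Reagents that add atoms: none
Why: Rhodium-catalysed dehydrogenative silylation (silane alcoholysis) should join the fragments through an O–Si bond under neutral conditions that spare oxirane, ester and olefins, and any enantiomer of 5 carried over from the resolution becomes a separable diastereomer here.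

**Step 9**
Reactants: 11 (silyl ether of 5 with 10)
Product: 12 (S)-1-{(S)-6-[(2S,3S)-3-ethenyl-3-methyloxiran-2-yl]-2,2-dimethyl-3,6-dihydro-2H-1,2-oxasilin-4-yl}-4-methylpent-3-en-1-yl (Z)-2-methylbut-2-enoate
Conditions: second-generation Hoveyda–Grubbs catalyst (H2IMes)Cl2Ru(=CH-C6H4-2-OiPr) (5 mol%), toluene (5 mM), 80 °C
Reagents that add atoms: none
Why: Silicon-tethered ring-closing metathesis between the carbinol vinyl group and the 1,1-disubstituted allylsilane olefin should close the six-membered oxasiline, in which the trisubstituted olefin is necessarily Z; the vinyl group on the oxirane is trans to the carbinol chain and cannot close a ring with it, and the prenyl and angelate olefins are inert.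

**Step 10**
Reactants: 12 (oxasiline carrying the vinyl oxirane)
Product: 14 (S)-2-[(1R,5R,6S)-5,6-dihydroxy-4-methylcyclohex-3-en-1-yl]-6-methylhepta-1,5-dien-3-yl (Z)-2-methylbut-2-enoate, via silylene acetal 13 (not isolated)
Conditions: BF3·OEt2 (0.3 equiv), 2,6-di-tert-butylpyridine (0.3 equiv), CH2Cl2, −78 → −40 °C; then HF·pyridine, pyridine, THF, 0 °C
Reagents that add atoms: none
Why: BF3 on the oxirane oxygen should ionise the tertiary allylic C–O bond from the rotamer in which the vinyl group lies over the oxirane C–C bond, giving the cisoid methyl-substituted allyl cation with a boron alkoxide on the neighbouring carbon; its CH2 terminus is captured by the γ-carbon of the cyclic allylsiloxane (SE2′), and the β-silyl cation collapses by C-to-O silyl transfer to that alkoxide, which releases BF3 and gives silylene acetal 13, cleaved to the diol by HF·pyridine. The closest known reaction types are the epoxide-initiated, allylsilane-terminated cation–olefin cyclisation (intramolecular Hosomi–Sakurai reaction) and the Lewis-acid allylations of cyclic allylsiloxanes made by silicon-tethered metathesis; the step is also the laboratory counterpart of the linalyl/neryl cation closure of terpene cyclases. The carbocycle closes in a 6-endo sense with respect to the allyl cation (the new C=C(CH3) bond lies inside the ring) and in an exo sense with respect to the allylsilane (the new C=CH2 lies outside it). The only new stereocentre, the ring methine, is controlled by the oxasiline ring: the silyloxy oxygen is held close to the plane of the allylsilane olefin, so the cation can reach only the face on which the oxirane-derived chain lies, the new ring forms cis-fused to the oxasiline, and the 1,1-disubstituted olefin ends cis to the neighbouring oxygen. The step needs ionisation at the tertiary allylic rather than the secondary oxirane carbon (secured by cation stability), the cisoid cation geometry (only this one can close, favoured because the vinyl group is cis only to a hydrogen on the oxirane), and attack at the allyl terminus (attack at the tertiary end would give a four-membered ring).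

**Step 11**
Reactants: 14 (cyclohexenediol)
Product: 15 (S)-2-[(1S,2S,3S,4R,6R)-2,3-dihydroxy-1-methyl-7-oxabicyclo[4.1.0]heptan-4-yl]-6-methylhepta-1,5-dien-3-yl (Z)-2-methylbut-2-enoate
Conditions: VO(acac)2 (5 mol%), t-BuOOH (1.2 equiv), CH2Cl2, 0 °C → rt
Reagents that add atoms: tert-butyl hydroperoxide, CC(C)(C)OO
Why: Hydroxyl-directed epoxidation: the allylic and the homoallylic hydroxyl on the same face should both deliver oxygen to the ring olefin syn to themselves, which sets the two oxirane carbons, while the side-chain olefins have no free directing hydroxyl.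

**Step 12**
Reactants: 15 (epoxy diol)
Product: 16 (1R,2S,3S,4R,6R)-3-hydroxy-1-methyl-4-{(S)-6-methyl-3-[((Z)-2-methylbut-2-enoyl)oxy]hepta-1,5-dien-2-yl}-7-oxabicyclo[4.1.0]heptan-2-yl (Z)-2-methylbut-2-enoate
Conditions: angelic anhydride (1.1 equiv), Cs2CO3, MeCN, 0 °C → rt
Reagents that add atoms: angelic anhydride, C/C=C(/C)C(=O)OC(=O)/C(C)=C\C
Why: Site-selective O-acylation: the pseudo-equatorial hydroxyl next to the oxirane should be esterified in preference to the axial hydroxyl flanked by the branched side chain, and the anhydride with carbonate base avoids angelate-to-tiglate isomerisation.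

**Step 13**
Reactants: 16 (epoxy bis-angelate)
Product: 17 (1S,2S,3S,5R,6S)-3-chloro-2,6-dihydroxy-2-methyl-5-{(S)-6-methyl-3-[((Z)-2-methylbut-2-enoyl)oxy]hepta-1,5-dien-2-yl}cyclohexyl (Z)-2-methylbut-2-enoate
Conditions: pyridinium chloride (3 equiv), CHCl3, 0 °C → rt
Reagents that add atoms: pyridinium chloride, [Cl-].c1cc[nH+]cc1
Why: Acid-mediated oxirane opening by chloride under trans-diaxial (Fürst–Plattner) control should occur at the secondary carbon remote from the acyloxy group, with inversion there placing Cl anti to the tertiary hydroxyl, whose configuration is retained.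

**Step 14**
Reactants: 17 (chlorohydrin)
Product: 18 (1S,2S,3S,5R,6S)-3-chloro-5-{(S)-4-[(R)-3,3-dimethyloxiran-2-yl]-3-[((Z)-2-methylbut-2-enoyl)oxy]but-1-en-2-yl}-2,6-dihydroxy-2-methylcyclohexyl (Z)-2-methylbut-2-enoate
Conditions: D-fructose-derived Shi ketone (1 equiv), Oxone (KHSO5), NaHCO3 (pH ≈ 8), Na2EDTA, MeCN–H2O, 0 °C
Reagents that add atoms: potassium peroxymonosulfate (Oxone), [K+].[O-]S(=O)(=O)OO
Why: Shi asymmetric epoxidation: the chiral dioxirane should epoxidise the electron-rich trisubstituted olefin in preference to the 1,1-disubstituted and the two conjugated angelate olefins and give the (R)-oxirane through the spiro transition state, while the near-neutral buffer keeps the chlorohydrin from closing.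

**Compound list**
1 | (E)-3-methylpent-2-en-4-yn-1-ol | C#C/C(C)=C/CO | starting material
2 | (E)-3-methylpent-2-en-4-ynal | C#C/C(C)=C/C=O | intermediate
3 | rac-(E)-5-methylhepta-1,4-dien-6-yn-3-ol | C=CC(O)/C=C(C)/C#C | intermediate
4 | (S)-1-[(2S,3S)-3-ethynyl-3-methyloxiran-2-yl]prop-2-en-1-ol | C=C[C@H](O)[C@@H]1O[C@@]1(C)C#C | intermediate
5 | (S)-1-[(2S,3S)-3-ethenyl-3-methyloxiran-2-yl]prop-2-en-1-ol | C=C[C@H](O)[C@@H]1O[C@@]1(C)C=C | intermediate
6 | methyl (S)-oxirane-2-carboxylate | COC(=O)[C@@H]1CO1 | starting material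
7 | methyl (S)-2-hydroxy-5-methylhex-4-enoate | COC(=O)[C@@H](O)CC=C(C)C | intermediate
8 | (S)-1-(dimethylsilyl)-2-[(dimethylsilyl)methyl]-6-methylhept-5-ene-2,3-diol | C[SiH](C)CC(O)(C[SiH](C)C)[C@@H](O)CC=C(C)C | intermediate
9 | (S)-2-[(dimethylsilyl)methyl]-6-methylhepta-1,5-dien-3-ol | C[SiH](C)CC(=C)[C@@H](O)CC=C(C)C | intermediate
10 | (S)-2-[(dimethylsilyl)methyl]-6-methylhepta-1,5-dien-3-yl (Z)-2-methylbut-2-enoate | C[SiH](C)CC(=C)[C@H](CC=C(C)C)OC(=O)/C(C)=C\C | intermediate
11 | (S)-2-{[dimethyl({(S)-1-[(2S,3S)-3-ethenyl-3-methyloxiran-2-yl]prop-2-en-1-yl}oxy)silyl]methyl}-6-methylhepta-1,5-dien-3-yl (Z)-2-methylbut-2-enoate | C=C[C@H](O[Si](C)(C)CC(=C)[C@H](CC=C(C)C)OC(=O)/C(C)=C\C)[C@@H]1O[C@@]1(C)C=C | intermediate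
12 | (S)-1-{(S)-6-[(2S,3S)-3-ethenyl-3-methyloxiran-2-yl]-2,2-dimethyl-3,6-dihydro-2H-1,2-oxasilin-4-yl}-4-methylpent-3-en-1-yl (Z)-2-methylbut-2-enoate | C[Si]1(C)CC([C@H](CC=C(C)C)OC(=O)/C(C)=C\C)=C[C@H](O1)[C@@H]2O[C@@]2(C)C=C | intermediate
13 | (S)-2-[(3aS,4R,7aR)-2,2,7-trimethyl-3a,4,5,7a-tetrahydrobenzo[d][1,3,2]dioxasilol-4-yl]-6-methylhepta-1,5-dien-3-yl (Z)-2-methylbut-2-enoate | C=C([C@H](CC=C(C)C)OC(=O)/C(C)=C\C)[C@H]1CC=C(C)[C@H]2O[Si](C)(C)O[C@@H]12 | intermediate
14 | (S)-2-[(1R,5R,6S)-5,6-dihydroxy-4-methylcyclohex-3-en-1-yl]-6-methylhepta-1,5-dien-3-yl (Z)-2-methylbut-2-enoate | C=C([C@H](CC=C(C)C)OC(=O)/C(C)=C\C)[C@H]1CC=C(C)[C@@H](O)[C@H]1O | intermediate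
15 | (S)-2-[(1S,2S,3S,4R,6R)-2,3-dihydroxy-1-methyl-7-oxabicyclo[4.1.0]heptan-4-yl]-6-methylhepta-1,5-dien-3-yl (Z)-2-methylbut-2-enoate | C=C([C@H](CC=C(C)C)OC(=O)/C(C)=C\C)[C@H]1C[C@H]2O[C@@]2(C)[C@@H](O)[C@H]1O | intermediate
16 | (1R,2S,3S,4R,6R)-3-hydroxy-1-methyl-4-{(S)-6-methyl-3-[((Z)-2-methylbut-2-enoyl)oxy]hepta-1,5-dien-2-yl}-7-oxabicyclo[4.1.0]heptan-2-yl (Z)-2-methylbut-2-enoate | C=C([C@H](CC=C(C)C)OC(=O)/C(C)=C\C)[C@H]1C[C@H]2O[C@@]2(C)[C@@H](OC(=O)/C(C)=C\C)[C@H]1O | intermediate
17 | (1S,2S,3S,5R,6S)-3-chloro-2,6-dihydroxy-2-methyl-5-{(S)-6-methyl-3-[((Z)-2-methylbut-2-enoyl)oxy]hepta-1,5-dien-2-yl}cyclohexyl (Z)-2-methylbut-2-enoate | C=C([C@H](CC=C(C)C)OC(=O)/C(C)=C\C)[C@H]1C[C@H](Cl)[C@@](C)(O)[C@@H](OC(=O)/C(C)=C\C)[C@H]1O | intermediate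
18 | (1S,2S,3S,5R,6S)-3-chloro-5-{(S)-4-[(R)-3,3-dimethyloxiran-2-yl]-3-[((Z)-2-methylbut-2-enoyl)oxy]but-1-en-2-yl}-2,6-dihydroxy-2-methylcyclohexyl (Z)-2-methylbut-2-enoate | C=C([C@H](C[C@H]1OC1(C)C)OC(=O)/C(C)=C\C)[C@H]1C[C@H](Cl)[C@@](C)(O)[C@@H](OC(=O)/C(C)=C\C)[C@H]1O | target

**Total steps:** 14. **Longest linear sequence:** 11 steps (steps 1–4 and 8–14); the silane branch (steps 5–7) joins at step 8.

**Steps most likely to fail**

Step 10. What may go wrong: ionisation of the oxirane from the transoid rotamer, whose cation cannot close and is lost by hydride shift or proton loss, or capture that is too slow because the siloxane-bound allylsilane is a weak nucleophile. The fallback fixes the cisoid geometry in a ring before any cation is made. It sets out from 5: ring expansion of the vinyl oxirane with Cu(hfacac)2 (toluene, 80 °C) should give (S)-1-[(R)-3-methyl-2,5-dihydrofuran-2-yl]prop-2-en-1-ol F1, with the surviving C–O bond keeping its configuration. Silylation with 10 as in step 8 gives (S)-2-{[dimethyl({(S)-1-[(R)-3-methyl-2,5-dihydrofuran-2-yl]prop-2-en-1-yl}oxy)silyl]methyl}-6-methylhepta-1,5-dien-3-yl (Z)-2-methylbut-2-enoate F2, and metathesis as in step 9 gives (S)-1-{(S)-2,2-dimethyl-6-[(R)-3-methyl-2,5-dihydrofuran-2-yl]-3,6-dihydro-2H-1,2-oxasilin-4-yl}-4-methylpent-3-en-1-yl (Z)-2-methylbut-2-enoate F3. TMSOTf (CH2Cl2, −78 °C) then opens the prenyl-type cyclic allylic ether, which can only give the cisoid cation; the same allylsilane capture (Hosomi–Sakurai allylation of an allylic ether) returns the route at 13 and, after the HF·pyridine treatment, at 14.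

Step 12. What may go wrong: acylation of the axial hydroxyl, double acylation, or acyl migration between the two cis hydroxyls under the basic conditions. The fallback replaces kinetic discrimination by tin-mediated regiocontrol. It sets out from 15: Bu2SnO (toluene, azeotropic removal of water) should give the dibutylstannylene acetal of 15 F4, in which the oxygen of the pseudo-equatorial hydroxyl is the activated one. Angelic anhydride at room temperature should then acylate that oxygen only, and aqueous work-up returns the route at 16.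

Step 3. What may go wrong: a small rate difference between the enantiomers of 3 (the olefin carries a methyl group cis to the carbinol), so that 4 forms with eroded enantiomeric and erythro purity. The fallback separates resolution from epoxidation. It sets out from 3: lipase-catalysed acylation (Candida antarctica lipase B, vinyl acetate, hexane) should esterify the (R)-alcohol to (R)-(E)-5-methylhepta-1,4-dien-6-yn-3-yl acetate F6 and leave (S)-(E)-5-methylhepta-1,4-dien-6-yn-3-ol F5. F5 is then epoxidised with a full equivalent of t-BuOOH under Ti(OiPr)4/L-(+)-DIPT (matched, now only a diastereoselective epoxidation) and returns the route at 4.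

**Further compounds**
F1 | step 10 | (S)-1-[(R)-3-methyl-2,5-dihydrofuran-2-yl]prop-2-en-1-ol | C=C[C@H](O)[C@@H]1OCC=C1C
F2 | step 10 | (S)-2-{[dimethyl({(S)-1-[(R)-3-methyl-2,5-dihydrofuran-2-yl]prop-2-en-1-yl}oxy)silyl]methyl}-6-methylhepta-1,5-dien-3-yl (Z)-2-methylbut-2-enoate | C=C[C@H](O[Si](C)(C)CC(=C)[C@H](CC=C(C)C)OC(=O)/C(C)=C\C)[C@@H]1OCC=C1C
F3 | step 10 | (S)-1-{(S)-2,2-dimethyl-6-[(R)-3-methyl-2,5-dihydrofuran-2-yl]-3,6-dihydro-2H-1,2-oxasilin-4-yl}-4-methylpent-3-en-1-yl (Z)-2-methylbut-2-enoate | C[Si]1(C)CC([C@H](CC=C(C)C)OC(=O)/C(C)=C\C)=C[C@H](O1)[C@@H]2OCC=C2C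
F4 | step 12 | dibutylstannylene acetal of 15 (2,2-dibutyl-1,3,2-dioxastannolane cis-fused at the two carbinol carbons) | C=C([C@H](CC=C(C)C)OC(=O)/C(C)=C\C)[C@H]1C[C@H]2O[C@@]2(C)[C@H]3O[Sn](CCCC)(CCCC)O[C@@H]13
F5 | step 3 | (S)-(E)-5-methylhepta-1,4-dien-6-yn-3-ol | C=C[C@H](O)/C=C(C)/C#C
F6 | step 3 | (R)-(E)-5-methylhepta-1,4-dien-6-yn-3-yl acetate | C=C[C@@H](OC(C)=O)/C=C(C)/C#C
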